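## Structural features

Target 16 is an isoflavan: a chromane (aromatic ring A fused through C4a and C8a to the dihydropyran ring C) that carries a 2,3,4,5-tetramethoxyphenyl ring (ring B) on C3. Ring A has a free phenol at C7 and a methoxy group at C8, so O1, the C8 oxygen and the C7 oxygen sit on three neighbouring carbons; ring B is substituted everywhere except C6'. C3 (S) is the only stereocentre, so no two stereocentres stand next to each other. It is a benzylic methine between the methylene groups C2 and C4 and has no heteroatom through which chirality could be relayed. The fragile points are the electron-rich phenol (oxidation), the aryl methyl ethers (strong Lewis acids) and above all the C3–H bond, which becomes acidic or eliminable whenever C2 is at the aldehyde, acetal or oxocarbenium level. The real difficulty is therefore to build an isolated tertiary benzylic carbon enantioselectively and to keep it intact to the end. The key step uses the fact that O1–C8a–C4a–C4 is a latent ortho-quinone methide of ring A, whose formation is helped by the C7 oxygen para to C4a, while C2–C3 with ring B corresponds to a β-aryl enol ether. A [4+2] union of the two forms C3–C4, O1–C2, ring C and the C3 stereocentre together.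

## Logic of the disconnections

16 ⇒ 15. Only the O7–CH2Ph bond is involved: a benzyl group is placed on the C7 oxygen. A free hydroxyl para to the benzylic carbon would divert the ring-forming ionisation towards a para-quinone methide and make every intermediate oxidation-prone, while the ether oxygen still assists ionisation. Nothing is gained in skeleton. The forward step must remove benzyl without touching the benzylic C3–H or the aryl ethers.

15 ⇒ 14. C2–H is exchanged for C2–OMe. This turns the saturated pyran into a cyclic O-aryl O-methyl acetal, the retron of a hetero-Diels–Alder reaction with an enol ether. The forward step must deliver hydride to C2 without letting C3 lose its proton.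

14 ⇒ 5 + 12 (through 13). The C3–C4 and O1–C2 bonds are cut. The molecule falls into an A-ring half and a B-ring half of similar size, and ring C and both stereocentres of 14 disappear at once, leaving two achiral partners. The forward step must generate 13 from 5 without oligomerisation, place the aryl-bearing carbon of 12 on the methide carbon, and select one face of that carbon through a chiral acid. 12 must be a single alkene isomer so that only one family of transition states is in play.

5 ⇒ 4. A benzylic C–H bond of the CH2OH group is cut back to the aldehyde, which is the handle for the next two disconnections. The forward reduction must be worked up without acid because 5 ionises easily.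

4 ⇒ 3. The O4–CH2Ph bond is cut. The forward step must tell the two phenols apart; the hydrogen bond of the 2-hydroxyl to the formyl group and the higher acidity of the 4-hydroxyl allow this.

3 ⇒ 1. The aryl–CHO bond is cut. The two activated free positions of 1 are equivalent, so only one monoformyl product is possible. The demand is to stop at monoformylation.

12 ⇒ 9 + 10. The C=C bond is cut. This gives a B-ring aldehyde and a one-carbon phosphonium salt. The demand is control, or separation, of alkene geometry.

9 ⇒ 6. The aryl–CHO bond is cut. The two free positions of 6 are equivalent and each is ortho to a methoxy group, so lithiation and formylation are regiochemically unambiguous.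

## Other disconnections considered

Alternative 1: The cut is C4–C4a plus O1–C2, made on the unprotected A ring. In the forward step, 1 would add through the carbon ortho to one hydroxyl and para to the other to the iminium ion formed from 2-(2,3,4,5-tetramethoxyphenyl)prop-2-enal A1 and a chiral secondary amine. The enamine would then be protonated at C3 under catalyst control, and the neighbouring phenol would close on the aldehyde to give the lactol (3S)-8-methoxy-3-(2,3,4,5-tetramethoxyphenyl)chromane-2,7-diol A2. Silane reduction of A2 would give 16.
- In favour: no protecting group is needed, the 7-hydroxyl is present from the start, and 1 and A1 would reach 16 in two steps. On step and protecting-group economy this plan is better than the chosen one. Regiochemistry of the first bond is as secure as in the chosen plan, because the two nucleophilic positions of 1 are equivalent.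
- Against: C3 is made by proton transfer to an α-aryl enamine. A2 is in equilibrium with its open-chain α-aryl aldehyde form, which the same amine can return to the enamine, so the C3 configuration can equilibrate for as long as the catalyst is present. A1 is a polymerisation-prone acrolein whose electron-rich aryl group lowers its electrophilicity. A2 still carries a nucleophilic resorcinol-type ring that can add to a second molecule of A1.
- Comparison: both plans cut ring C at two bonds and both leave an oxygen on C2 for silane removal. The chosen plan makes C3 in a carbon–carbon bond-forming event and delivers an acetal that cannot enolise; alternative 1 makes it in a reversible carbon–hydrogen bond-forming event. The chosen plan pays for this with a benzyl group and about four more steps.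

Alternative 2: C3 is removed as a single carbon atom, cutting C2–C3 and C3–C4. The precursors are 6-(benzyloxy)-7-methoxybenzofuran A3 and 3-chloro-3-(2,3,4,5-tetramethoxyphenyl)-3H-diazirine A4. In the forward step the arylchlorocarbene from A4 would cyclopropanate the furan C2=C3 bond, and the chlorocyclopropane would open with loss of chloride to 7-(benzyloxy)-8-methoxy-3-(2,3,4,5-tetramethoxyphenyl)chromenylium chloride A5.
- In favour: ring A, O1, C2 and C4 are carried in a stable aromatic heterocycle, and the aryl-bearing carbon enters in one operation. The union is as convergent as the chosen one, and it is better in having no alkene geometry to control.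
- Against: A5 is flat and achiral, so the key step sets no stereocentre. C3 would have to be created afterwards by an enantioselective two-stage reduction of the pyrylium ring, which is less precedented. A4 would come from 9 in about three steps ending in a hypochlorite oxidation, which a tetramethoxyphenyl ring may not tolerate (ring chlorination). Electron-rich aryl chlorodiazirines are thermally sensitive, high-energy compounds. This kind of carbon insertion is best established for indoles and pyrroles, and the less nucleophilic benzofuran π bond would compete less well with carbene dimerisation.
- Comparison: both plans join an A-ring piece and a B-ring piece in one step and form two skeletal bonds. The chosen plan creates ring C and the C3 configuration together; alternative 2 separates ring construction from stereocontrol. Step counts are close (about three steps each to A3 and A4, then insertion, reductions and hydrogenolysis), and the alternative carries the greater hazard.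

Alternative 3: The cut is the aryl ether bond O1–C8a, on a precursor in which C3 is quaternary: the prochiral diol 2-[4-(benzyloxy)-2-iodo-3-methoxybenzyl]-2-(2,3,4,5-tetramethoxyphenyl)propane-1,3-diol A6. In the forward step copper(I) with a chiral diamine would couple one of the two enantiotopic hydroxymethyl groups with the aryl iodide to give (S)-[7-(benzyloxy)-8-methoxy-3-(2,3,4,5-tetramethoxyphenyl)chroman-3-yl]methanol A7. Oxidation to (R)-7-(benzyloxy)-8-methoxy-3-(2,3,4,5-tetramethoxyphenyl)chromane-3-carbaldehyde A8 and rhodium-mediated decarbonylation with retention would give 15.
- In favour: desymmetrising O-arylation of 2-(2-halobenzyl)propane-1,3-diols is an established route to chromanes with a quaternary C3. The stereocentre of A7 and A8 cannot epimerise, which is better than the chosen plan, where C3 sits next to an acetal. No acid-labile intermediate is involved. Differentiating two identical groups with a metal–ligand complex is arguably a better understood source of selectivity than face selection on an enol ether with no binding site for the catalyst, so here the alternative is at least the equal.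
- Against: a carbon is installed only to be removed, at the cost of an oxidation and a decarbonylation that needs stoichiometric rhodium or high temperature. The alkyl–rhodium intermediate is tertiary and benzylic with β-hydrogens on C2 and C4, so β-hydride elimination competes with stereoretentive reductive elimination. The aryl iodide is flanked by a methoxy group and the benzylic chain, a hindered site for Ullmann coupling. A6 needs roughly five steps of malonate chemistry and ester reduction.
- Comparison: the chosen plan forms two bonds and the ring in the stereo-defining step, alternative 3 forms one. On step economy the chosen plan is clearly shorter (eight steps against about eleven).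

Key step: step 6

Remarks before the steps:
- Structure check: 5, 12 and 14 were checked atom by atom against 16. The 4-benzyloxy and 3-methoxy groups of 5 become the C7 and C8 substituents, and 2,3-trans with 3S corresponds to the descriptor (2R,3S). No correction was needed. C3 keeps the descriptor S in 14, 15 and 16 because the priority order C2 > aryl > C4 > H holds throughout.
- Assumption: for a methide with no substituent on its carbon, the catalyst enantiomer that gives the 3S series cannot be deduced with certainty. The (R)-catalyst is written; its mirror image is to be used if the first analytical run shows the opposite sense. TRIP is 3,3'-bis(2,4,6-triisopropylphenyl)-1,1'-binaphthyl-2,2'-diyl hydrogen phosphate.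
- Design points added to the bare disconnection:
  - The C7 oxygen stays benzylated to block the para-quinone methide channel.
  - Only the E isomer of 12 is used.
  - 5 is added slowly over molecular sieves, so the methide stays dilute and the released water cannot hydrolyse 12.
  - In step 7 the silane is present before the acid.
- Numbering: species that persist in the flask and the quinone methide are numbered. Short-lived ions within a single mechanistic event (σ-complexes, the oxaphosphetane, the C2 oxocarbenium ion of step 7) are described in the Why lines only.

## Route

Step 1
Reactants: 1 2-methoxyresorcinol (2-methoxybenzene-1,3-diol)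
Product: 3 2,4-dihydroxy-3-methoxybenzaldehyde, via aryl iminium chloride 2 (not isolated)
Conditions: POCl3 (1.2 equiv), DMF (1.3 equiv), MeCN, −10 °C to rt; then H2O, 50 °C
Reagents that add atoms: N,N-dimethylformamide CN(C)C=O; water O
Why: Vilsmeier–Haack formylation: the chloroiminium ion attacks the position ortho to one hydroxyl and para to the other (the two such positions of 1 are equivalent), and iminium salt 2 is hydrolysed to the aldehyde; the first formyl group deactivates the ring against a second.

Step 2
Reactants: 3 2,4-dihydroxy-3-methoxybenzaldehyde
Product: 4 4-(benzyloxy)-2-hydroxy-3-methoxybenzaldehyde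
Conditions: BnBr (1.05 equiv), KHCO3 (1.2 equiv), DMF, 40 °C
Reagents that add atoms: benzyl bromide BrCc1ccccc1
Why: Williamson etherification under weak-base control: the 4-hydroxyl (para to the formyl group) is the more acidic and the 2-hydroxyl is tied up in a hydrogen bond to the carbonyl oxygen, so bicarbonate should give the 4-O-benzyl ether selectively.

Step 3
Reactants: 4 4-(benzyloxy)-2-hydroxy-3-methoxybenzaldehyde
Product: 5 4-(benzyloxy)-2-hydroxy-3-methoxybenzyl alcohol
Conditions: NaBH4 (1.0 equiv), THF–MeOH 4:1, 0 °C; pH 7 buffer work-up; used within a day
Reagents that add atoms: none
Why: Borohydride reduction of an aryl aldehyde; the benzyl ether is inert, and the neutral work-up avoids premature ionisation of the electron-rich salicyl alcohol.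

Step 4
Reactants: 6 1,2,3,4-tetramethoxybenzene
Product: 9 2,3,4,5-tetramethoxybenzaldehyde, via aryllithium 7 (not isolated), via lithium hemiaminal alkoxide 8 (not isolated)
Conditions: n-BuLi (1.1 equiv), TMEDA (1.1 equiv), THF, 0 °C; DMF (1.5 equiv), 0 °C to rt; 1 M HCl
Reagents that add atoms: N,N-dimethylformamide CN(C)C=O
Why: Directed ortho-metalation then formylation: a methoxy group directs lithiation to the adjacent free position (the two free positions of 6 are equivalent), aryllithium 7 adds to DMF, and the tetrahedral adduct 8 collapses to the aldehyde on acidic work-up.

Step 5
Reactants: 9 2,3,4,5-tetramethoxybenzaldehyde; 10 (methoxymethyl)triphenylphosphonium chloride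
Product: 12 (E)-1-(2-methoxyvinyl)-2,3,4,5-tetramethoxybenzene, via methoxymethylidene ylide 11 (not isolated)
Conditions: 10 (1.4 equiv), KOtBu (1.3 equiv), THF, 0 °C; then 9, 0 °C to rt; chromatography on Et3N-deactivated silica, E fraction collected
Reagents that add atoms: none
Why: Wittig methoxymethylenation: ylide 11, formed by deprotonation of 10, adds to the aldehyde and the oxaphosphetane collapses to the enol ether and triphenylphosphine oxide; the reaction gives both alkene geometries, so only the E fraction is taken on, its geometry to be confirmed by the large trans vinyl coupling constant.

Step 6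
Reactants: 5 4-(benzyloxy)-2-hydroxy-3-methoxybenzyl alcohol; 12 (E)-1-(2-methoxyvinyl)-2,3,4,5-tetramethoxybenzene
Product: 14 (2R,3S)-7-(benzyloxy)-2,8-dimethoxy-3-(2,3,4,5-tetramethoxyphenyl)chromane, via ortho-quinone methide 13 (not isolated)
Conditions: (R)-TRIP (10 mol%), 5 Å MS, PhMe, 0 °C to rt; 5 (1.3 equiv) added over 6 h to 12 (1.0 equiv); Et3N quench
Reagents that add atoms: none
Why: The phosphoric acid protonates the benzylic hydroxyl of 5, water leaves with the help of the para benzyloxy and ortho hydroxyl donors, and the ortho-quinone methide 13 stays hydrogen-bonded to the phosphate through its oxygen. The aryl-bearing β-carbon of enol ether 12 adds to the exocyclic CH2 of 13 and the developing oxocarbenium carbon is captured by the methide oxygen, a concerted but asynchronous inverse-electron-demand oxa-Diels–Alder reaction; the closest known reaction type is the chiral phosphoric acid catalysed [4+2] cycloaddition of in situ generated ortho-quinone methides with enol ethers, enamides and styrenes. The pyran ring is closed by the cycloaddition itself as a [4+2] ring formation, which in the stepwise limit is a 6-exo-trig attack of the phenolic oxygen on the oxocarbenium ion. C3 is set by the catalyst: the phosphate, held on the methide oxygen and paired with the developing oxocarbenium ion, leaves one enantiotopic face of the enol ether β-carbon open inside the pocket of the 3,3'-aryl groups. C2 is set relative to C3 by suprafacial addition to the E alkene (2,3-trans) and is of no later consequence. The step needs regioselectivity (aryl on C3, acetal on C2), secured by the polarisation of enol ether and methide; chemoselectivity for the enol ether over Friedel–Crafts attack by the electron-rich rings, secured by slow addition of 5 and the much higher nucleophilicity of the enol ether; and face selectivity, which rests on the catalyst alone because the methide carbon is unsubstituted.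

Step 7
Reactants: 14 (2R,3S)-7-(benzyloxy)-2,8-dimethoxy-3-(2,3,4,5-tetramethoxyphenyl)chromane
Product: 15 (S)-7-(benzyloxy)-8-methoxy-3-(2,3,4,5-tetramethoxyphenyl)chromane
Conditions: Et3SiH (3 equiv), TMSOTf (0.2 equiv), CH2Cl2, −78 to −40 °C; aq NaHCO3 at −40 °C
Reagents that add atoms: none
Why: Silane reduction of an acetal under silyl triflate catalysis (ionic hydrogenation): the more basic exocyclic methoxy oxygen is silylated, the C2–OMe bond ionises to the cyclic oxocarbenium ion, and Et3SiH delivers hydride to C2; no bond to C3 is touched, and low temperature, excess silane and the absence of base should keep proton loss from C3 slower than hydride capture.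

Step 8
Reactants: 15 (S)-7-(benzyloxy)-8-methoxy-3-(2,3,4,5-tetramethoxyphenyl)chromane
Product: 16 (S)-8-methoxy-3-(2,3,4,5-tetramethoxyphenyl)chroman-7-ol
Conditions: H2 (1 atm), 10% Pd/C, EtOAc–EtOH, rt
Reagents that add atoms: none
Why: Hydrogenolysis of a benzyl aryl ether over palladium; the chromane C–O bonds (aryl–O and non-benzylic alkyl–O) and the methyl ethers are inert, and the C3–H stereocentre is not affected under neutral conditions at room temperature.

## Compound list

1 | 2-methoxyresorcinol | COc1c(O)cccc1O | starting material
2 | [(2,4-dihydroxy-3-methoxyphenyl)methylidene]dimethyliminium chloride | C[N+](C)=Cc1ccc(O)c(OC)c1O.[Cl-] | intermediate (not isolated)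
3 | 2,4-dihydroxy-3-methoxybenzaldehyde | O=Cc1ccc(O)c(OC)c1O | intermediate
4 | 4-(benzyloxy)-2-hydroxy-3-methoxybenzaldehyde | O=Cc1ccc(OCc2ccccc2)c(OC)c1O | intermediate
5 | 4-(benzyloxy)-2-hydroxy-3-methoxybenzyl alcohol | OCc1ccc(OCc2ccccc2)c(OC)c1O | intermediate
6 | 1,2,3,4-tetramethoxybenzene | COc1ccc(OC)c(OC)c1OC | starting material
7 | (2,3,4,5-tetramethoxyphenyl)lithium | [Li]c1cc(OC)c(OC)c(OC)c1OC | intermediate (not isolated)
8 | lithium (dimethylamino)(2,3,4,5-tetramethoxyphenyl)methanolate (racemic) | [Li+].[O-]C(N(C)C)c1cc(OC)c(OC)c(OC)c1OC | intermediate (not isolated)
9 | 2,3,4,5-tetramethoxybenzaldehyde | O=Cc1cc(OC)c(OC)c(OC)c1OC | intermediate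
10 | (methoxymethyl)triphenylphosphonium chloride | COC[P+](c1ccccc1)(c1ccccc1)c1ccccc1.[Cl-] | starting material
11 | (methoxymethylidene)triphenylphosphorane | COC=P(c1ccccc1)(c1ccccc1)c1ccccc1 | intermediate (not isolated)
12 | (E)-1-(2-methoxyvinyl)-2,3,4,5-tetramethoxybenzene | CO/C=C/c1cc(OC)c(OC)c(OC)c1OC | intermediate
13 | 3-(benzyloxy)-2-methoxy-6-methylidenecyclohexa-2,4-dien-1-one | C=C1C=CC(OCc2ccccc2)=C(OC)C1=O | intermediate (not isolated)
14 | (2R,3S)-7-(benzyloxy)-2,8-dimethoxy-3-(2,3,4,5-tetramethoxyphenyl)chromane (2,3-trans) | COc1cc([C@H]2[C@H](OC)Oc3c(ccc(OCc4ccccc4)c3OC)C2)c(OC)c(OC)c1OC | intermediate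
15 | (S)-7-(benzyloxy)-8-methoxy-3-(2,3,4,5-tetramethoxyphenyl)chromane | COc1cc([C@H]2COc3c(ccc(OCc4ccccc4)c3OC)C2)c(OC)c(OC)c1OC | intermediate
16 | (S)-8-methoxy-3-(2,3,4,5-tetramethoxyphenyl)chroman-7-ol | COc1cc([C@H]2COc3c(ccc(O)c3OC)C2)c(OC)c(OC)c1OC | target

## Step count and least certain steps

Total step count: 8. Longest linear sequence: 6 (steps 1, 2, 3, 6, 7, 8).

Step 6 (key step).
- What may go wrong: face selection at the enol ether carbon may be insufficient, because the catalyst is anchored only to the methide oxygen, the enol ether has no hydrogen-bond donor, and the methide carbon carries no substituent. The water released may hydrolyse the enol ether. The unsubstituted methide may oligomerise by Friedel–Crafts attack of electron-rich rings.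
- Fallback (the stereocentre is set by asymmetric hydrogenation and not by the cycloaddition): it sets out from 5 and 12, and alkene geometry no longer matters, so the unseparated Wittig mixture could serve. With an achiral acid (diphenyl phosphate, CH2Cl2, rt) the same cycloaddition should give racemic 7-(benzyloxy)-2,8-dimethoxy-3-(2,3,4,5-tetramethoxyphenyl)chromane F1 as a mixture of C2 epimers. TsOH (cat.) in toluene at 80 °C should eliminate methanol to give 7-(benzyloxy)-8-methoxy-3-(2,3,4,5-tetramethoxyphenyl)-4H-chromene F2, a cyclic trisubstituted enol ether. Iridium-catalysed asymmetric hydrogenation with a chiral N,P ligand (H2, CH2Cl2), the ligand enantiomer chosen for the S product, returns to the route at 15.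

Step 7.
- What may go wrong: proton loss from C3 of the oxocarbenium ion towards the conjugated 4H-chromene, followed by unselective reprotonation, would erode the enantiomeric purity. Ionisation of the endocyclic C2–O1 bond would lead, after hydride transfer, to ring opening.
- Fallback (no oxocarbenium ion in a non-nucleophilic medium; the ring is opened and re-closed): it sets out from 14. Mild aqueous acid (AcOH–H2O–THF, rt) should give the lactol (3S)-7-(benzyloxy)-8-methoxy-3-(2,3,4,5-tetramethoxyphenyl)chroman-2-ol F3. NaBH4 in EtOH at 0 °C should reduce the small standing amount of open-chain aldehyde faster than it enolises and give (S)-3-(benzyloxy)-6-[3-hydroxy-2-(2,3,4,5-tetramethoxyphenyl)propyl]-2-methoxyphenol F4. Mitsunobu cyclisation (PPh3, DIAD, THF, 0 °C) of the phenol onto the primary alcohol returns to the route at 15.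

Step 5.
- What may go wrong: an unfavourable E/Z ratio, incomplete chromatographic separation of the isomers, and hydrolysis of the enol ether on silica.
- Fallback (stereospecific Horner–Wittig route): it sets out from 9. Lithiated (methoxymethyl)diphenylphosphine oxide (LDA, THF, −78 °C) adds to 9 to give two diastereomeric β-hydroxy phosphine oxides that can be separated by crystallisation or chromatography. The threo isomer, racemic (1R*,2S*)-2-(diphenylphosphoryl)-2-methoxy-1-(2,3,4,5-tetramethoxyphenyl)ethan-1-ol F5, undergoes stereospecific syn elimination of diphenylphosphinate with NaH in THF and returns to the route at 12 as the E isomer only.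

Step 2.
- What may go wrong: over-alkylation to the bis-ether, or alkylation at the chelated 2-hydroxyl.
- Fallback (protect both, then remove one under chelation control): it sets out from 3. Exhaustive benzylation (BnBr 2.5 equiv, K2CO3, DMF) gives 2,4-bis(benzyloxy)-3-methoxybenzaldehyde F6. MgBr2·OEt2 (PhMe–Et2O, reflux) cleaves only the benzyl ether ortho to the carbonyl group through magnesium chelation and returns to the route at 4.

## Further compounds

F1 | step 6 | racemic 7-(benzyloxy)-2,8-dimethoxy-3-(2,3,4,5-tetramethoxyphenyl)chromane (C2 epimers) | COc1cc(C2C(OC)Oc3c(ccc(OCc4ccccc4)c3OC)C2)c(OC)c(OC)c1OC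
F2 | step 6 | 7-(benzyloxy)-8-methoxy-3-(2,3,4,5-tetramethoxyphenyl)-4H-chromene | COc1cc(C2=COc3c(ccc(OCc4ccccc4)c3OC)C2)c(OC)c(OC)c1OC
F3 | step 7 | (3S)-7-(benzyloxy)-8-methoxy-3-(2,3,4,5-tetramethoxyphenyl)chroman-2-ol (anomer mixture) | COc1cc([C@H]2C(O)Oc3c(ccc(OCc4ccccc4)c3OC)C2)c(OC)c(OC)c1OC
F4 | step 7 | (S)-3-(benzyloxy)-6-[3-hydroxy-2-(2,3,4,5-tetramethoxyphenyl)propyl]-2-methoxyphenol | COc1cc([C@@H](CO)Cc2ccc(OCc3ccccc3)c(OC)c2O)c(OC)c(OC)c1OC
F5 | step 5 | racemic (1R*,2S*)-2-(diphenylphosphoryl)-2-methoxy-1-(2,3,4,5-tetramethoxyphenyl)ethan-1-ol (one enantiomer drawn) | CO[C@@H]([C@@H](O)c1cc(OC)c(OC)c(OC)c1OC)P(=O)(c1ccccc1)c1ccccc1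
F6 | step 2 | 2,4-bis(benzyloxy)-3-methoxybenzaldehyde | O=Cc1ccc(OCc2ccccc2)c(OC)c1OCc1ccccc1
A1 | alternative 1 | 2-(2,3,4,5-tetramethoxyphenyl)prop-2-enal | C=C(C=O)c1cc(OC)c(OC)c(OC)c1OC
A2 | alternative 1 | (3S)-8-methoxy-3-(2,3,4,5-tetramethoxyphenyl)chromane-2,7-diol (anomer mixture) | COc1cc([C@H]2C(O)Oc3c(ccc(O)c3OC)C2)c(OC)c(OC)c1OC
A3 | alternative 2 | 6-(benzyloxy)-7-methoxybenzofuran | COc1c(OCc2ccccc2)ccc2ccoc12
A4 | alternative 2 | 3-chloro-3-(2,3,4,5-tetramethoxyphenyl)-3H-diazirine | COc1cc(C2(Cl)N=N2)c(OC)c(OC)c1OC
A5 | alternative 2 | 7-(benzyloxy)-8-methoxy-3-(2,3,4,5-tetramethoxyphenyl)chromenylium chloride | COc1cc(-c2c[o+]c3c(OC)c(OCc4ccccc4)ccc3c2)c(OC)c(OC)c1OC.[Cl-]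
A6 | alternative 3 | 2-[4-(benzyloxy)-2-iodo-3-methoxybenzyl]-2-(2,3,4,5-tetramethoxyphenyl)propane-1,3-diol | COc1cc(C(CO)(CO)Cc2ccc(OCc3ccccc3)c(OC)c2I)c(OC)c(OC)c1OC
A7 | alternative 3 | (S)-[7-(benzyloxy)-8-methoxy-3-(2,3,4,5-tetramethoxyphenyl)chroman-3-yl]methanol | COc1cc([C@@]2(CO)COc3c(ccc(OCc4ccccc4)c3OC)C2)c(OC)c(OC)c1OC
A8 | alternative 3 | (R)-7-(benzyloxy)-8-methoxy-3-(2,3,4,5-tetramethoxyphenyl)chromane-3-carbaldehyde | COc1cc([C@@]2(C=O)COc3c(ccc(OCc4ccccc4)c3OC)C2)c(OC)c(OC)c1OC
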